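Compare the two runs at one time before reckoning anything.

| setting | zeta | eta | flask |
|---|---|---|---|
| Z | 0.092 M | 0.092 M | 0.092 M |
| L | 1.1 equiv | 1.1 equiv | 1.10 equiv |
| E | 1.2 equiv | 0.60 equiv | 1.20 equiv |
| remark | the very flask that is asked about, followed so far | run made earlier |  |
| time |  |  | 20 h |

- zeta (time / h: X / %, Z / %): 0.500: 4.7, 65.0; 0.667: 6.6, 60.4; 1.33: 12.4, 49.7; 2.00: 13.2, 43.1; 3.00: 12.3, 38.3; 5.00: 11.1, 31.2; 8.00: 8.3, 25.9
- eta (time / h: X / %, Z / %): 0.500: 2.1, 81.3; 0.833: 2.8, 78.4; 1.33: 4.8, 74.7; 2.50: 4.3, 71.8; 5.00: 2.8, 66.1; 8.00: 2.4, 61.0; 15.0: 1.0, 55.6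

(readings scatter by 0.5 percentage points)

* when, up to 20 h, the flask holds most X
* the amount of X, in percent of the Z charged, at that time
* earliest time at which at least nineteen twentieths of that best amount are there
* latest time at which they still are



Which charge sets how much Z has gone at a given time? E, I say. At 1.33 h the zeta run has lost 0.419 of the Z charged per equivalent of E charged, and the eta run 0.422. Call this figure the take. The two readings agree, so at that time the Z lost goes in step with the E charged; this is a proportion of amounts, and it gives no rate order.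

But Z goes on falling after X stops, so does the take survive? Only as a figure for a stated time. At 8.00 h the zeta run reads 0.618 and the eta run 0.650, both higher than before.

And the peak? My own reckoning stays with the readings. Zeta reads X at 12.4% at 1.33 h, 13.2% at 2.00 h and 12.3% at 3.00 h, so I put the top between 1.33 h and 3.00 h.

The forecast, seeing a rise that “stops abruptly”, gives 13.5% at 1.7 h, with the level held from 1.38 h to 2.6 h.

The flask gives 13.6% at 1.84 h, and holds the level asked for from 1.36 h to 2.56 h. The forecast stands on all four counts, and the flask offers a window of 1.20 h.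

    Z + E → D (k = 0.00400 L mol⁻¹ s⁻¹)
    E + L → Q (k = 0.00590 L mol⁻¹ s⁻¹)
    D + Q → X (k = 0.00490 L mol⁻¹ s⁻¹)
    X ⇌ G (K = 1.60, k = 2.10 × 10⁻⁴ s⁻¹)
    Z + X → J (k = 0.00260 L mol⁻¹ s⁻¹)

At its best time the flask holds Z at 45.2%, a take of 0.457, and E, the limiting reagent, at 3.26%. In this flask X has a half-life of 1.0 h by Z + X → J at 0.232 h, short against the 20 h allowed, yet at 20.0 h that step runs at 0.16 of the forward rate of X → G. With E at 4.80 equiv, the take of 1.33 h asks for 2.01 of the Z charged, more than the charge, so Z should go and E should remain. That neighbour ends with Z at 0% and E at 56.6% of its charge, and its best X is 42.0%.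

The readings are simulated for substances that don't exist.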